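**Assumption:** the stereodescriptor in the SMILES is read as the (R)-2-methylbutanoyl group, and the route is built for that enantiomer.

## Retrosynthetic overview

1. The Ar–CH2–Ar' bridge is cut at the CH2–C bond to the acylphloroglucinol ring (ring A): an intermolecular Michael addition of ring A to an o-quinone methide released from the C8 Mannich base of the chromanone. The CH2 carbon is put on the chromanone by a Mannich reaction.
2. Chromanone (benzene ring B plus pyranone ring C): Friedel–Crafts acylation/oxa-Michael closure of the symmetric 3,5-dimethoxy-4-methylphenol with 3-methylbut-2-enoic acid, then O-demethylation. The symmetry of the phenol fixes the methyl at C6.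
3. Ring A: the same phenol as its MOM ether, directed ortho-lithiation, Weinreb acylation with the (R)-2-methylbutanoyl unit, then BCl3 unmasking of the MOM ether and the ortho methyl ether only.
4. The (R) centre comes from Evans methylation of the N-butanoyl imide of (4R)-4-benzyloxazolidin-2-one. The common phenol comes from iridium-catalysed C–H borylation/oxidation of 2,6-dimethoxytoluene.
5. Ring order: both benzene rings are bought. The only ring built is pyranone ring C (step 3), before the two fragments are joined (step 13).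

## Route

**Step 1**
Reactants: 1 1,3-dimethoxy-2-methylbenzene (2,6-dimethoxytoluene)
Product: 2 2-(3,5-dimethoxy-4-methylphenyl)-4,4,5,5-tetramethyl-1,3,2-dioxaborolane
Conditions: B2pin2 (1.0 equiv), [Ir(OMe)(cod)]2 (1.5 mol%), 4,4'-di-tert-butyl-2,2'-bipyridine (3 mol%), THF, 80 °C, 16 h
Reagents that add atoms: bis(pinacolato)diboron, CC1(C)OB(OC1(C)C)B1OC(C)(C)C(C)(C)O1
Why: Iridium-catalysed C–H borylation is sterically controlled, so only the C–H flanked by two hydrogens (para to the methyl, meta to both methoxy groups) reacts.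

**Step 2**
Reactants: 2 2-(3,5-dimethoxy-4-methylphenyl)-4,4,5,5-tetramethyl-1,3,2-dioxaborolane
Product: 3 3,5-dimethoxy-4-methylphenol
Conditions: KHSO5 (as 2KHSO5·KHSO4·K2SO4, 1.1 equiv), acetone/H2O, rt, 15 min
Reagents that add atoms: potassium peroxymonosulfate, [K+].[O-]S(=O)(=O)OO
Why: Boronate oxidation (aryl shift from boron to peroxide oxygen, then hydrolysis) gives the phenol at the borylated carbon without touching the ethers.

**Step 3**
Reactants: 3 3,5-dimethoxy-4-methylphenol; 4 3-methylbut-2-enoic acid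
Product: 6 5,7-dimethoxy-2,2,6-trimethyl-2,3-dihydro-4H-chromen-4-one, via aryl enone 5 (not isolated)
Conditions: 4 (1.2 equiv), P2O5/MeSO3H (1:10 w/w), 70 °C, 2 h; ice-water
Reagents that add atoms: none
Why: Friedel–Crafts acylation at either of the two equivalent positions ortho to the free OH, then intramolecular oxa-Michael closure through that only free hydroxyl, forms ring C with the methyl necessarily at C6.

**Step 4**
Reactants: 6 5,7-dimethoxy-2,2,6-trimethyl-2,3-dihydro-4H-chromen-4-one
Product: 7 5,7-dihydroxy-2,2,6-trimethyl-2,3-dihydro-4H-chromen-4-one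
Conditions: BBr3 (4 equiv), CH2Cl2, −78 °C → rt, 12 h; MeOH, then H2O
Reagents that add atoms: none
Why: Lewis-acid ether cleavage removes the chelated 5-OMe first and the 7-OMe on warming, while the ring oxygen (a vinylogous ester oxygen, a poor donor) is expected to stay intact.

**Step 5**
Reactants: 7 5,7-dihydroxy-2,2,6-trimethyl-2,3-dihydro-4H-chromen-4-one
Product: 8 8-[(dimethylamino)methyl]-5,7-dihydroxy-2,2,6-trimethyl-2,3-dihydro-4H-chromen-4-one
Conditions: Me2N=CH2+ I− (1.1 equiv), Et3N (1.1 equiv), CH2Cl2, 0 °C → rt, 3 h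
Reagents that add atoms: N,N-dimethylmethyleneiminium iodide (Eschenmoser's salt), C[N+](C)=C.[I-]
Why: Intermolecular phenol Mannich reaction; the preformed iminium ion attacks C8, the only unsubstituted aromatic carbon, ortho to the acidic 7-OH.

**Step 6**
Reactants: 9 (4R)-4-benzyl-1,3-oxazolidin-2-one; 10 butanoyl chloride
Product: 11 (4R)-4-benzyl-3-butanoyl-1,3-oxazolidin-2-one
Conditions: Et3N (1.5 equiv), DMAP (10 mol%), CH2Cl2, 0 °C → rt
Reagents that add atoms: none
Why: DMAP-catalysed nucleophilic acyl substitution (N-acylation) gives the imide cleanly.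

**Step 7**
Reactants: 11 (4R)-4-benzyl-3-butanoyl-1,3-oxazolidin-2-one
Product: 13 (4R)-4-benzyl-3-[(2R)-2-methylbutanoyl]-1,3-oxazolidin-2-one, via sodium Z-enolate 12 (not isolated)
Conditions: NaN(SiMe3)2 (1.1 equiv), THF, −78 °C, 1 h; MeI (5 equiv), −78 °C, 4 h; chromatography to a single diastereomer
Reagents that add atoms: iodomethane, CI
Why: Evans asymmetric alkylation: the chelated Z-enolate is methylated on the face away from the benzyl group, setting the (2R) centre (about 10:1 d.r. before purification).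

**Step 8**
Reactants: 13 (4R)-4-benzyl-3-[(2R)-2-methylbutanoyl]-1,3-oxazolidin-2-one
Product: 15 (2R)-2-methylbutanoic acid, via lithium peroxycarboxylate 14 (not isolated)
Conditions: LiOH·H2O (2 equiv), 30% H2O2 (4 equiv), THF/H2O 3:1, 0 °C, 2 h; aq. Na2SO3; then 1 M HCl, Et2O extraction
Reagents that add atoms: hydrogen peroxide, OO
Why: Hydroperoxide cleavage of the exocyclic imide carbonyl, then sulfite reduction of the peracid, frees the acid without epimerisation and returns the auxiliary.

**Step 9**
Reactants: 15 (2R)-2-methylbutanoic acid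
Product: 17 (2R)-N-methoxy-N,2-dimethylbutanamide, via acyl imidazole 16 (not isolated)
Conditions: CDI (1.1 equiv), CH2Cl2, rt, 1 h; MeNH(OMe)·HCl (1.3 equiv), rt, 12 h
Reagents that add atoms: N,O-dimethylhydroxylamine hydrochloride, CNOC.Cl
Why: Carboxyl activation as the acyl imidazole and aminolysis (amide coupling) proceed under near-neutral conditions that leave the α-centre alone.

**Step 10**
Reactants: 3 3,5-dimethoxy-4-methylphenol
Product: 18 1,3-dimethoxy-5-(methoxymethoxy)-2-methylbenzene
Conditions: MOMCl (1.3 equiv), i-Pr2NEt (1.5 equiv), CH2Cl2, 0 °C → rt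
Reagents that add atoms: chloromethyl methyl ether, COCCl
Why: O-Alkylation of the phenol installs a strong ortho-directing group that is later removed in the same operation as the neighbouring methyl ether.

**Step 11**
Reactants: 18 1,3-dimethoxy-5-(methoxymethoxy)-2-methylbenzene; 17 (2R)-N-methoxy-N,2-dimethylbutanamide
Product: 21 (2R)-1-[2,4-dimethoxy-6-(methoxymethoxy)-3-methylphenyl]-2-methylbutan-1-one, via aryllithium 19 (not isolated), via tetrahedral lithium adduct 20 (not isolated)
Conditions: 18 (1.3 equiv), n-BuLi (1.25 equiv), THF, 0 °C, 1 h; then 17 (1.0 equiv), −78 → 0 °C; sat. aq. NH4Cl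
Reagents that add atoms: none
Why: Directed ortho-metalation between OMOM and OMe (both free ring positions are equivalent) followed by Weinreb ketone synthesis, whose stable chelated adduct prevents over-addition and α-epimerisation.

**Step 12**
Reactants: 21 (2R)-1-[2,4-dimethoxy-6-(methoxymethoxy)-3-methylphenyl]-2-methylbutan-1-one
Product: 22 (2R)-1-(2,6-dihydroxy-4-methoxy-3-methylphenyl)-2-methylbutan-1-one
Conditions: BCl3 (3.5 equiv, 1 M in CH2Cl2), CH2Cl2, −78 → 0 °C, 2 h; H2O
Reagents that add atoms: none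
Why: Chelation-controlled ether cleavage: BCl3 removes the MOM group and then only the 2-OMe (ortho to the carbonyl and twisted between acyl and methyl), leaving the para 4-OMe.

**Step 13**
Reactants: 8 8-[(dimethylamino)methyl]-5,7-dihydroxy-2,2,6-trimethyl-2,3-dihydro-4H-chromen-4-one; 22 (2R)-1-(2,6-dihydroxy-4-methoxy-3-methylphenyl)-2-methylbutan-1-one
Product: 24 (2R)-1-{3-[(5,7-dihydroxy-2,2,6-trimethyl-4-oxo-3,4-dihydro-2H-chromen-8-yl)methyl]-2,6-dihydroxy-4-methoxy-5-methylphenyl}-2-methylbutan-1-one, via o-quinone methide 23 (not isolated)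
Conditions: 8 (1.2 equiv), 22 (1.0 equiv), 1,4-dioxane, 100 °C, N2 sweep, 4 h
Reagents that add atoms: none
Why: Thermal loss of dimethylamine from the Mannich base gives the o-quinone methide, and the only free ring carbon of 22 adds to it in an intermolecular Michael addition followed by rearomatisation; the stereocentre is remote and untouched.

## Compound list

1 | 1,3-dimethoxy-2-methylbenzene (2,6-dimethoxytoluene) | COc1cccc(OC)c1C | starting material
2 | 2-(3,5-dimethoxy-4-methylphenyl)-4,4,5,5-tetramethyl-1,3,2-dioxaborolane | COc1cc(cc(OC)c1C)B1OC(C)(C)C(C)(C)O1 | intermediate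
3 | 3,5-dimethoxy-4-methylphenol | COc1cc(O)cc(OC)c1C | intermediate
4 | 3-methylbut-2-enoic acid | CC(C)=CC(=O)O | starting material
5 | 1-(6-hydroxy-2,4-dimethoxy-3-methylphenyl)-3-methylbut-2-en-1-one | CC(C)=CC(=O)c1c(O)cc(OC)c(C)c1OC | intermediate
6 | 5,7-dimethoxy-2,2,6-trimethyl-2,3-dihydro-4H-chromen-4-one | COc1cc2OC(C)(C)CC(=O)c2c(OC)c1C | intermediate
7 | 5,7-dihydroxy-2,2,6-trimethyl-2,3-dihydro-4H-chromen-4-one | Cc1c(O)cc2OC(C)(C)CC(=O)c2c1O | intermediate
8 | 8-[(dimethylamino)methyl]-5,7-dihydroxy-2,2,6-trimethyl-2,3-dihydro-4H-chromen-4-one | CN(C)Cc1c(O)c(C)c(O)c2c1OC(C)(C)CC2=O | intermediate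
9 | (4R)-4-benzyl-1,3-oxazolidin-2-one | O=C1N[C@H](Cc2ccccc2)CO1 | starting material
10 | butanoyl chloride | CCCC(Cl)=O | starting material
11 | (4R)-4-benzyl-3-butanoyl-1,3-oxazolidin-2-one | CCCC(=O)N1[C@H](Cc2ccccc2)COC1=O | intermediate
12 | sodium (Z)-enolate of 11 | CC/C=C(\[O-])N1[C@H](Cc2ccccc2)COC1=O.[Na+] | intermediate
13 | (4R)-4-benzyl-3-[(2R)-2-methylbutanoyl]-1,3-oxazolidin-2-one | CC[C@@H](C)C(=O)N1[C@H](Cc2ccccc2)COC1=O | intermediate
14 | lithium (2R)-2-methylbutaneperoxoate | CC[C@@H](C)C(=O)O[O-].[Li+] | intermediate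
15 | (2R)-2-methylbutanoic acid | CC[C@@H](C)C(=O)O | intermediate
16 | (2R)-1-(1H-imidazol-1-yl)-2-methylbutan-1-one | CC[C@@H](C)C(=O)n1ccnc1 | intermediate
17 | (2R)-N-methoxy-N,2-dimethylbutanamide | CC[C@@H](C)C(=O)N(C)OC | intermediate
18 | 1,3-dimethoxy-5-(methoxymethoxy)-2-methylbenzene | COCOc1cc(OC)c(C)c(OC)c1 | intermediate
19 | [2,4-dimethoxy-6-(methoxymethoxy)-3-methylphenyl]lithium | [Li]c1c(OC)c(C)c(OC)cc1OCOC | intermediate
20 | lithium (2R)-1-[2,4-dimethoxy-6-(methoxymethoxy)-3-methylphenyl]-1-[methoxy(methyl)amino]-2-methylbutan-1-olate (carbinol carbon unassigned) | CC[C@@H](C)C([O-])(N(C)OC)c1c(OC)c(C)c(OC)cc1OCOC.[Li+] | intermediate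
21 | (2R)-1-[2,4-dimethoxy-6-(methoxymethoxy)-3-methylphenyl]-2-methylbutan-1-one | CC[C@@H](C)C(=O)c1c(OC)c(C)c(OC)cc1OCOC | intermediate
22 | (2R)-1-(2,6-dihydroxy-4-methoxy-3-methylphenyl)-2-methylbutan-1-one | CC[C@@H](C)C(=O)c1c(O)c(C)c(OC)cc1O | intermediate
23 | 5-hydroxy-2,2,6-trimethyl-8-methylidene-2,3-dihydro-4H-chromene-4,7(8H)-dione | C=C1C(=O)C(C)=C(O)C2=C1OC(C)(C)CC2=O | intermediate
24 | (2R)-1-{3-[(5,7-dihydroxy-2,2,6-trimethyl-4-oxo-3,4-dihydro-2H-chromen-8-yl)methyl]-2,6-dihydroxy-4-methoxy-5-methylphenyl}-2-methylbutan-1-one | CC[C@@H](C)C(=O)c1c(O)c(C)c(OC)c(Cc2c(O)c(C)c(O)c3c2OC(C)(C)CC3=O)c1O | target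

## Step count and risks

Total steps: 13. Longest linear sequence: 7 steps (6, 7, 8, 9, 11, 12, 13).

**Step 13 (fragment union).** Amine loss from 8 may be sluggish, or the methylene bridge may exchange and give symmetric dimers. The fallback sets out from 22 and comes back at 24 by reversing the roles of the two partners. Compound 22 is aminomethylated with Eschenmoser's salt and Et3N in CH2Cl2 at its only free ring carbon to give (2R)-1-{3-[(dimethylamino)methyl]-2,6-dihydroxy-4-methoxy-5-methylphenyl}-2-methylbutan-1-one F5. F5 is heated with chromanone 7 (2 equiv, cheap and recoverable) in 1,4-dioxane. It loses dimethylamine to the ring A quinone methide 3-hydroxy-5-methoxy-4-methyl-6-methylidene-2-[(2R)-2-methylbutanoyl]cyclohexa-2,4-dien-1-one F6, which C8 of 7 traps by Michael addition to give 24.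

**Step 11 (hindered aryllithium plus α-branched Weinreb amide).** Addition may be slow. The fallback sets out from 15 and 3 and comes back at 22 through a Fries route. Acid 15 is converted with oxalyl chloride and catalytic DMF into (2R)-2-methylbutanoyl chloride F2. F2 acylates phenol 3 (Et3N, CH2Cl2) to 3,5-dimethoxy-4-methylphenyl (2R)-2-methylbutanoate F3. A TiCl4-mediated Fries rearrangement (CH2Cl2, 0 °C → rt) moves the acyl group to one of the two equivalent ortho carbons and gives (2R)-1-(6-hydroxy-2,4-dimethoxy-3-methylphenyl)-2-methylbutan-1-one F4. BCl3 as in step 12 then removes the 2-OMe to give 22. The enantiomeric purity must be checked by chiral HPLC on this path.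

**Step 4 (double demethylation).** The 7-OMe may resist, or the pyranone ring may open under forcing Lewis-acid conditions and reclose to the 8-methyl isomer. The fallback sets out from 6 and comes back at 7 in two milder stages. BCl3 (1.2 equiv, CH2Cl2, −78 → 0 °C) cleaves only the chelated 5-OMe to give 5-hydroxy-7-methoxy-2,2,6-trimethyl-2,3-dihydro-4H-chromen-4-one F1. The 7-OMe, para to the carbonyl, is then removed by SN2 attack of NaSEt in DMF at 110 °C to give 7.

## Further compounds

F1 | step 4 | 5-hydroxy-7-methoxy-2,2,6-trimethyl-2,3-dihydro-4H-chromen-4-one | COc1cc2OC(C)(C)CC(=O)c2c(O)c1C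
F2 | step 11 | (2R)-2-methylbutanoyl chloride | CC[C@@H](C)C(Cl)=O
F3 | step 11 | 3,5-dimethoxy-4-methylphenyl (2R)-2-methylbutanoate | CC[C@@H](C)C(=O)Oc1cc(OC)c(C)c(OC)c1
F4 | step 11 | (2R)-1-(6-hydroxy-2,4-dimethoxy-3-methylphenyl)-2-methylbutan-1-one | CC[C@@H](C)C(=O)c1c(O)cc(OC)c(C)c1OC
F5 | step 13 | (2R)-1-{3-[(dimethylamino)methyl]-2,6-dihydroxy-4-methoxy-5-methylphenyl}-2-methylbutan-1-one | CC[C@@H](C)C(=O)c1c(O)c(C)c(OC)c(CN(C)C)c1O
F6 | step 13 | 3-hydroxy-5-methoxy-4-methyl-6-methylidene-2-[(2R)-2-methylbutanoyl]cyclohexa-2,4-dien-1-one | CC[C@@H](C)C(=O)C1=C(O)C(C)=C(OC)C(=C)C1=O
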